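**Strategy.** Ring numbering: C1 (acrylic acid), C2 (OH), C3 (hydroxypropenyl), C4 (quaternary), C5 (CH2), C6 (acyloxy). The ring is disconnected at C1–C2: the γ-hydroxy-α-methylene acid motif spanning C2, C1 and the acrylate is the retron of a carbonyl allylation. An open-chain aldehyde (future C2) carrying a (Z)-2-(bromomethyl)enoate undergoes indium-mediated intramolecular Barbier allylation. This closes the cyclohexane, creates C1 and C2 and unveils the exo-methylene acrylate in one operation, under control of the resident C3, C4 and C6 centres. The chain stems from an enantioselective Ireland–Claisen rearrangement (C3/C4, including the quaternary carbon) and a catalytic vinylogous Mukaiyama aldol (C6). The side-chain ester and the allylic hydroxyl are introduced last.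

Key step: step 13

Assumption: the facial sense of the (4S,5S)-diazaborolidine in step 5 is taken by analogy with simple (E)-allyl esters; if the antipodal (2S,3S) pair of 10 is delivered, the (4R,5R)-reagent is used with no other change.

Step 1
Reactants: 1 ethyl 3-methylbut-2-enoate
Product: 3 [(1-ethoxy-3-methylbuta-1,3-dien-1-yl)oxy]triethylsilane, via lithium dienolate 2 (not isolated)
Conditions: LiN(i-Pr)2, THF, −78 °C; then Et3SiCl, −78 °C → rt
Reagents that add atoms: chlorotriethylsilane, CC[Si](Cl)(CC)CC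
Why: Kinetic γ-deprotonation of the β,β-dimethyl enoate gives the extended lithium dienolate, which is silylated on oxygen (silyl ketene acetal formation) to give the dienol ether used as vinylogous nucleophile; no stereocentre is formed.

Step 2
Reactants: 3 [(1-ethoxy-3-methylbuta-1,3-dien-1-yl)oxy]triethylsilane; 4 2-[(4-methoxyphenyl)methoxy]acetaldehyde
Product: 5 ethyl (2E,5S)-6-[(4-methoxyphenyl)methoxy]-3-methyl-5-(triethylsilyloxy)hex-2-enoate
Conditions: [Cu((S,S)-Ph-pybox)](SbF6)2 (5 mol %), CH2Cl2, −78 °C; NaHCO3 work-up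
Reagents that add atoms: none
Why: Catalytic enantioselective vinylogous Mukaiyama aldol addition, in which the divalent copper–pybox complex binds the α-alkoxy aldehyde as a five-membered chelate and shields one face, so that γ-attack of the dienolate should set the (5S)-carbinol (the future ring C6) and the (2E)-enoate, the silyl group being transferred to the aldolate oxygen.

Step 3
Reactants: 5 ethyl (2E,5S)-6-[(4-methoxyphenyl)methoxy]-3-methyl-5-(triethylsilyloxy)hex-2-enoate
Product: 6 (2E,5S)-6-[(4-methoxyphenyl)methoxy]-3-methyl-5-(triethylsilyloxy)hex-2-en-1-ol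
Conditions: i-Bu2AlH (2.2 equiv), CH2Cl2, −78 °C; Rochelle salt work-up
Reagents that add atoms: none
Why: 1,2-Reduction of the conjugated ester by the aluminium hydride at low temperature gives the (E)-allylic alcohol without touching the silyl and benzyl ethers or the stereocentre.

Step 4
Reactants: 6 (2E,5S)-6-[(4-methoxyphenyl)methoxy]-3-methyl-5-(triethylsilyloxy)hex-2-en-1-ol; 7 3-methylbut-3-enoic acid
Product: 8 (2E,5S)-6-[(4-methoxyphenyl)methoxy]-3-methyl-5-(triethylsilyloxy)hex-2-en-1-yl 3-methylbut-3-enoate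
Conditions: DCC, DMAP (5 mol %), CH2Cl2, 0 °C
Reagents that add atoms: none
Why: Steglich esterification of the primary allylic alcohol under carbodiimide activation at 0 °C should give the β,γ-unsaturated ester without migration of its double bond; no stereocentre is affected.

Step 5
Reactants: 8 (2E,5S)-6-[(4-methoxyphenyl)methoxy]-3-methyl-5-(triethylsilyloxy)hex-2-en-1-yl 3-methylbut-3-enoate
Product: 10 (2R,3R,5S)-3-ethenyl-6-[(4-methoxyphenyl)methoxy]-3-methyl-2-(prop-1-en-2-yl)-5-(triethylsilyloxy)hexanoic acid, via boron ketene acetal 9 (not isolated)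
Conditions: (4S,5S)-2-bromo-1,3-bis{[3,5-bis(trifluoromethyl)phenyl]sulfonyl}-4,5-diphenyl-1,3,2-diazaborolidine (1.2 equiv), Et3N, toluene/hexane, −78 °C, then 4 °C → rt; aqueous work-up
Reagents that add atoms: none
Why: Enantioselective Ireland–Claisen rearrangement, in which soft enolisation by the chiral bromoborane/amine pair gives the boron ketene acetal with the isopropenyl group cis to the allylic oxygen, the [3,3]-shift through a chair with the chain of the (E)-alkene equatorial forms the hindered bond to the quaternary carbon with the anti (2R,3R) relationship, and the C2-symmetric diazaborolidine shields one enolate face to fix the absolute configuration independently of the remote silyloxy centre.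

Step 6
Reactants: 10 (2R,3R,5S)-3-ethenyl-6-[(4-methoxyphenyl)methoxy]-3-methyl-2-(prop-1-en-2-yl)-5-(triethylsilyloxy)hexanoic acid
Product: 11 (2R,3R,5S)-3-ethenyl-6-[(4-methoxyphenyl)methoxy]-3-methyl-2-(prop-1-en-2-yl)-5-(triethylsilyloxy)hexan-1-ol
Conditions: LiAlH4, THF, 0 °C → rt
Reagents that add atoms: none
Why: Hydride reduction of the carboxylic acid to the primary alcohol, with ethers and isolated alkenes inert and the α-stereocentre safe under these non-enolising conditions.

Step 7
Reactants: 11 (2R,3R,5S)-3-ethenyl-6-[(4-methoxyphenyl)methoxy]-3-methyl-2-(prop-1-en-2-yl)-5-(triethylsilyloxy)hexan-1-ol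
Product: 12 triethyl{[(2R,3R,5S)-3-ethenyl-6-[(4-methoxyphenyl)methoxy]-3-methyl-2-(prop-1-en-2-yl)-5-(triethylsilyloxy)hexyl]oxy}silane
Conditions: Et3SiCl, imidazole, CH2Cl2, 0 °C
Reagents that add atoms: chlorotriethylsilane, CC[Si](Cl)(CC)CC
Why: Silylation of the primary alcohol parks the future aldehyde carbon as a triethylsilyl ether that can later be oxidised directly.

Step 8
Reactants: 12 triethyl{[(2R,3R,5S)-3-ethenyl-6-[(4-methoxyphenyl)methoxy]-3-methyl-2-(prop-1-en-2-yl)-5-(triethylsilyloxy)hexyl]oxy}silane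
Product: 13 (2S,4R,5R)-4-ethenyl-4-methyl-5-(prop-1-en-2-yl)-2,6-bis(triethylsilyloxy)hexan-1-ol
Conditions: DDQ, CH2Cl2/pH 7 buffer, 0 °C
Reagents that add atoms: none
Why: Oxidative cleavage of the p-methoxybenzyl ether by DDQ in wet buffered solvent frees the primary alcohol while silyl ethers and unactivated alkenes survive.

Step 9
Reactants: 13 (2S,4R,5R)-4-ethenyl-4-methyl-5-(prop-1-en-2-yl)-2,6-bis(triethylsilyloxy)hexan-1-ol
Product: 14 (2S,4R,5R)-4-ethenyl-4-methyl-5-(prop-1-en-2-yl)-2,6-bis(triethylsilyloxy)hexanal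
Conditions: DMP (1,1,1-triacetoxy-1,2-benziodoxol-3-one), NaHCO3 (buffer), CH2Cl2, 0 °C → rt
Reagents that add atoms: none
Why: Periodinane oxidation under buffered, non-basic conditions should give the α-silyloxy aldehyde without epimerisation of the adjacent stereocentre.

Step 10
Reactants: 14 (2S,4R,5R)-4-ethenyl-4-methyl-5-(prop-1-en-2-yl)-2,6-bis(triethylsilyloxy)hexanal; 15 tert-butyl prop-2-enoate
Product: 16 tert-butyl (4S,6R,7R)-6-ethenyl-3-hydroxy-6-methyl-2-methylidene-7-(prop-1-en-2-yl)-4,8-bis(triethylsilyloxy)octanoate (both C3 epimers)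
Conditions: quinuclidine (0.5 equiv), MeOH (1 equiv), neat 15 (5 equiv), rt
Reagents that add atoms: none
Why: Morita–Baylis–Hillman reaction, in which the amine adds to the acrylate, the ammonium enolate attacks the activated α-oxygenated aldehyde and elimination regenerates the catalyst; the new carbinol centre is formed without control, which is immaterial because it is erased in the next step.

Step 11
Reactants: 16 tert-butyl (4S,6R,7R)-6-ethenyl-3-hydroxy-6-methyl-2-methylidene-7-(prop-1-en-2-yl)-4,8-bis(triethylsilyloxy)octanoate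
Product: 17 tert-butyl (2Z,4S,6R,7R)-2-(bromomethyl)-6-ethenyl-6-methyl-7-(prop-1-en-2-yl)-4,8-bis(triethylsilyloxy)oct-2-enoate
Conditions: NBS, Me2S, CH2Cl2, 0 °C → rt
Reagents that add atoms: N-bromosuccinimide, O=C1CCC(=O)N1Br
Why: The allylic alcohol is activated as an alkoxysulfonium salt and displaced by bromide with allylic transposition (SN2′), which should give the thermodynamically preferred (Z)-2-(bromomethyl)enoate with the chain trans to the ester and destroys the carbinol stereocentre of 16.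

Step 12
Reactants: 17 tert-butyl (2Z,4S,6R,7R)-2-(bromomethyl)-6-ethenyl-6-methyl-7-(prop-1-en-2-yl)-4,8-bis(triethylsilyloxy)oct-2-enoate
Product: 18 tert-butyl (2Z,4S,6R,7R)-2-(bromomethyl)-6-ethenyl-7-formyl-6,8-dimethyl-4-(triethylsilyloxy)nona-2,8-dienoate
Conditions: (COCl)2, DMSO, CH2Cl2, −78 → −40 °C; then i-Pr2NEt, −78 → −20 °C; used at once
Reagents that add atoms: none
Why: Swern oxidation of a primary triethylsilyl ether, in which the activated sulfonium reagent cleaves the primary silyl ether in situ and oxidises it to the aldehyde while the more hindered secondary silyl ether is retained, and the hindered amine at low temperature avoids epimerisation or conjugation of the α-isopropenyl aldehyde.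

Step 13
Reactants: 18 tert-butyl (2Z,4S,6R,7R)-2-(bromomethyl)-6-ethenyl-7-formyl-6,8-dimethyl-4-(triethylsilyloxy)nona-2,8-dienoate
Product: 20 tert-butyl 2-[(1S,2S,3R,4R,6S)-4-ethenyl-2-hydroxy-4-methyl-3-(prop-1-en-2-yl)-6-(triethylsilyloxy)cyclohexyl]prop-2-enoate, via allylindium dibromide 19 (not isolated)
Conditions: In powder (2 equiv), THF/H2O (3:1), rt, 0.01 M
Reagents that add atoms: none
Why: Indium inserts into the allylic C–Br bond of 18 to give the σ-allylindium 19, whose γ-carbon (future C1) attacks the tethered aldehyde (future C2) through a closed six-membered chair transition state with trivalent indium bridging the carbonyl oxygen and the CH2–In carbon, the double bond shifting to the exocyclic methylene of the acrylate (SE2′ carbonyl allylation). The closest known reaction type is the aqueous Barbier-type indium-mediated intramolecular allylation of aldehydes with 2-(bromomethyl)acrylates that gives ring-fused cis-γ-hydroxy-α-methylene esters. The cyclohexane is closed in a 6-exo-trig mode with respect to the carbonyl group, the new ring bond being C1–C2. C1 and C2 should come out cis because the (Z)-allylmetal geometry is retained, so that the metallacyclic chair is cis-fused to the forming carbocycle; C1 should be trans to the C6 silyloxy group because allylic 1,3-strain holds the C6–H bond in the plane of the allyl unit and the tether then delivers the aldehyde anti to the OSiEt3 group; the C2 hydroxyl should end trans to the C3 isopropenyl group because the fixed C3, C4 and C6 centres favour the chair with equatorial C4-methyl and C6-silyloxy groups, in which the coordinated carbonyl oxygen is axial. The step needs γ- over α-attack (secured by ring size, six against eight), diastereofacial control (secured by the three resident stereocentres as described) and survival of the epimerisable α-isopropenyl aldehyde (secured by the neutral, base-free medium); the tert-butyl ester prevents lactonisation of the cis-hydroxy ester.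

Step 14
Reactants: 20 tert-butyl 2-[(1S,2S,3R,4R,6S)-4-ethenyl-2-hydroxy-4-methyl-3-(prop-1-en-2-yl)-6-(triethylsilyloxy)cyclohexyl]prop-2-enoate
Product: 21 tert-butyl 2-[(1R,2S,3R,4R,6S)-2-(tert-butyldimethylsilyloxy)-4-ethenyl-4-methyl-3-(prop-1-en-2-yl)-6-(triethylsilyloxy)cyclohexyl]prop-2-enoate
Conditions: t-BuMe2SiOTf, 2,6-lutidine, CH2Cl2, −78 → −20 °C
Reagents that add atoms: tert-butyldimethylsilyl trifluoromethanesulfonate, CC(C)(C)[Si](C)(C)OS(=O)(=O)C(F)(F)F
Why: Silylation of the hindered secondary hydroxyl with the silyl triflate and a non-nucleophilic base at low temperature, conditions under which the tert-butyl ester and the triethylsilyl ether are untouched.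

Step 15
Reactants: 21 tert-butyl 2-[(1R,2S,3R,4R,6S)-2-(tert-butyldimethylsilyloxy)-4-ethenyl-4-methyl-3-(prop-1-en-2-yl)-6-(triethylsilyloxy)cyclohexyl]prop-2-enoate
Product: 22 tert-butyl 2-[(1R,2S,3R,4R,6S)-2-(tert-butyldimethylsilyloxy)-4-ethenyl-6-hydroxy-4-methyl-3-(prop-1-en-2-yl)cyclohexyl]prop-2-enoate
Conditions: PPTS (cat.), MeOH/CH2Cl2, 0 °C
Reagents that add atoms: none
Why: Acid-catalysed methanolysis removes the more labile triethylsilyl ether selectively in the presence of the secondary tert-butyldimethylsilyl ether and the tert-butyl ester.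

Step 16
Reactants: 23 (4R)-4-hydroxyoxolan-2-one
Product: 27 (4R)-4-hydroxy-3-methylideneoxolan-2-one, via dilithium dianion 24 (not isolated), via Mannich base 25 (not isolated), via trimethylammonium iodide 26 (not isolated)
Conditions: LiN(i-Pr)2 (2.2 equiv), THF, −78 °C; CH2=NMe2 I, −78 °C → rt; then MeI, MeOH, rt; then NaHCO3 (aq), CH2Cl2, rt
Reagents that add atoms: dimethyl(methylidene)ammonium iodide, C=[N+](C)C.[I-]
Why: α-Methylenation of the lactone, in which the alkoxide–enolate dianion undergoes a Mannich reaction at carbon and quaternisation followed by base-induced elimination of trimethylamine installs the exo-methylene group, the chiral-pool carbinol centre remaining untouched because its alkoxide is a poor leaving group.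

Step 17
Reactants: 27 (4R)-4-hydroxy-3-methylideneoxolan-2-one
Product: 30 (3R)-3,4-bis(tert-butyldimethylsilyloxy)-2-methylidenebutanoic acid, via lithium carboxylate 28 (not isolated), via tris-silyl derivative 29 (not isolated)
Conditions: LiOH·H2O (1.05 equiv), THF/H2O, 0 °C, concentrate; t-BuMe2SiCl, imidazole, DMF, rt; then K2CO3 (cat.), MeOH/THF/H2O, rt; citric acid to pH 5
Reagents that add atoms: lithium hydroxide, [Li+].[OH-]; tert-butyldimethylsilyl chloride, CC(C)(C)[Si](C)(C)Cl
Why: Saponification opens the lactone, exhaustive silylation traps the diol and the carboxylate, and mild methanolysis cleaves only the labile silyl ester, which should give the protected acid with the stereocentre unchanged.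

Step 18
Reactants: 22 tert-butyl 2-[(1R,2S,3R,4R,6S)-2-(tert-butyldimethylsilyloxy)-4-ethenyl-6-hydroxy-4-methyl-3-(prop-1-en-2-yl)cyclohexyl]prop-2-enoate; 30 (3R)-3,4-bis(tert-butyldimethylsilyloxy)-2-methylidenebutanoic acid
Product: 32 tert-butyl 2-[(1R,2S,3R,4R,6S)-6-{[(3R)-3,4-bis(tert-butyldimethylsilyloxy)-2-methylidenebutanoyl]oxy}-2-(tert-butyldimethylsilyloxy)-4-ethenyl-4-methyl-3-(prop-1-en-2-yl)cyclohexyl]prop-2-enoate, via mixed anhydride 31 (not isolated)
Conditions: 2,4,6-trichlorobenzoyl chloride, Et3N, toluene, rt; then 22, DMAP, toluene, rt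
Reagents that add atoms: none
Why: Yamaguchi esterification, in which DMAP attacks the mixed anhydride at the acrylic carbonyl and the acylpyridinium acylates the only free hydroxyl of 22 with retention at the carbinol carbon.

Step 19
Reactants: 32 tert-butyl 2-[(1R,2S,3R,4R,6S)-6-{[(3R)-3,4-bis(tert-butyldimethylsilyloxy)-2-methylidenebutanoyl]oxy}-2-(tert-butyldimethylsilyloxy)-4-ethenyl-4-methyl-3-(prop-1-en-2-yl)cyclohexyl]prop-2-enoate
Product: 33 tert-butyl 2-[(1R,2S,3S,4R,6S)-6-{[(3R)-3,4-bis(tert-butyldimethylsilyloxy)-2-methylidenebutanoyl]oxy}-2-(tert-butyldimethylsilyloxy)-4-ethenyl-3-(3-hydroxyprop-1-en-2-yl)-4-methylcyclohexyl]prop-2-enoate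
Conditions: SeO2 (0.5 equiv), t-BuOOH, CH2Cl2, 0 °C → rt
Reagents that add atoms: tert-butyl hydroperoxide, CC(C)(C)OO (terminal source of the oxygen atom, relayed by selenium dioxide, O=[Se]=O)
Why: Allylic oxidation with SeO2 (ene reaction, then [2,3]-sigmatropic shift) at the only electron-rich alkene that bears allylic hydrogens, the methyl group being preferred over the hindered ring methine, while the vinyl group (no allylic hydrogen) and the two electron-poor acrylates should stay inert.

Step 20
Reactants: 33 tert-butyl 2-[(1R,2S,3S,4R,6S)-6-{[(3R)-3,4-bis(tert-butyldimethylsilyloxy)-2-methylidenebutanoyl]oxy}-2-(tert-butyldimethylsilyloxy)-4-ethenyl-3-(3-hydroxyprop-1-en-2-yl)-4-methylcyclohexyl]prop-2-enoate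
Product: 35 2-[(1S,2S,3S,4R,6S)-6-{[(3R)-3,4-dihydroxy-2-methylidenebutanoyl]oxy}-4-ethenyl-2-hydroxy-3-(3-hydroxyprop-1-en-2-yl)-4-methylcyclohexyl]prop-2-enoic acid, via trimethylsilyl ester 34 (not isolated)
Conditions: Me3SiOTf, 2,6-lutidine, CH2Cl2, 0 °C; then HF·pyridine, pyridine, THF, 0 °C → rt; pH 6 buffer work-up
Reagents that add atoms: none
Why: The silyl triflate converts the tert-butyl ester into the silyl ester with loss of isobutene under non-protic conditions that leave the silyl ethers in place, and buffered fluoride then removes all silicon groups, so that the lactonisation-prone cis-γ-hydroxy acid is liberated only at the end and never under strongly acidic conditions.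

**Compound list**

1 | ethyl 3-methylbut-2-enoate | CCOC(=O)C=C(C)C | starting material
2 | lithium 1-ethoxy-3-methylbuta-1,3-dien-1-olate | [Li+].CCOC([O-])=CC(C)=C | intermediate
3 | [(1-ethoxy-3-methylbuta-1,3-dien-1-yl)oxy]triethylsilane | CCOC(=CC(C)=C)O[Si](CC)(CC)CC | intermediate
4 | 2-[(4-methoxyphenyl)methoxy]acetaldehyde | COc1ccc(COCC=O)cc1 | starting material
5 | ethyl (2E,5S)-6-[(4-methoxyphenyl)methoxy]-3-methyl-5-(triethylsilyloxy)hex-2-enoate | CCOC(=O)/C=C(\C)C[C@H](O[Si](CC)(CC)CC)COCc1ccc(OC)cc1 | intermediate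
6 | (2E,5S)-6-[(4-methoxyphenyl)methoxy]-3-methyl-5-(triethylsilyloxy)hex-2-en-1-ol | OC/C=C(\C)C[C@H](O[Si](CC)(CC)CC)COCc1ccc(OC)cc1 | intermediate
7 | 3-methylbut-3-enoic acid | C=C(C)CC(=O)O | starting material
8 | (2E,5S)-6-[(4-methoxyphenyl)methoxy]-3-methyl-5-(triethylsilyloxy)hex-2-en-1-yl 3-methylbut-3-enoate | C=C(C)CC(=O)OC/C=C(\C)C[C@H](O[Si](CC)(CC)CC)COCc1ccc(OC)cc1 | intermediate
9 | boron ketene acetal of 8 (enolate oxygen bound to the (4S,5S)-1,3-bis{[3,5-bis(trifluoromethyl)phenyl]sulfonyl}-4,5-diphenyl-1,3,2-diazaborolidin-2-yl group, isopropenyl cis to the allyloxy group) | C=C(C)/C=C(\OC/C=C(\C)C[C@H](O[Si](CC)(CC)CC)COCc1ccc(OC)cc1)OB1N(S(=O)(=O)c2cc(C(F)(F)F)cc(C(F)(F)F)c2)[C@@H](c2ccccc2)[C@H](c2ccccc2)N1S(=O)(=O)c1cc(C(F)(F)F)cc(C(F)(F)F)c1 | intermediate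
10 | (2R,3R,5S)-3-ethenyl-6-[(4-methoxyphenyl)methoxy]-3-methyl-2-(prop-1-en-2-yl)-5-(triethylsilyloxy)hexanoic acid | OC(=O)[C@H](C(C)=C)[C@@](C)(C=C)C[C@H](O[Si](CC)(CC)CC)COCc1ccc(OC)cc1 | intermediate
11 | (2R,3R,5S)-3-ethenyl-6-[(4-methoxyphenyl)methoxy]-3-methyl-2-(prop-1-en-2-yl)-5-(triethylsilyloxy)hexan-1-ol | OC[C@H](C(C)=C)[C@@](C)(C=C)C[C@H](O[Si](CC)(CC)CC)COCc1ccc(OC)cc1 | intermediate
12 | triethyl{[(2R,3R,5S)-3-ethenyl-6-[(4-methoxyphenyl)methoxy]-3-methyl-2-(prop-1-en-2-yl)-5-(triethylsilyloxy)hexyl]oxy}silane | CC[Si](CC)(CC)OC[C@H](C(C)=C)[C@@](C)(C=C)C[C@H](O[Si](CC)(CC)CC)COCc1ccc(OC)cc1 | intermediate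
13 | (2S,4R,5R)-4-ethenyl-4-methyl-5-(prop-1-en-2-yl)-2,6-bis(triethylsilyloxy)hexan-1-ol | CC[Si](CC)(CC)OC[C@H](C(C)=C)[C@@](C)(C=C)C[C@H](O[Si](CC)(CC)CC)CO | intermediate
14 | (2S,4R,5R)-4-ethenyl-4-methyl-5-(prop-1-en-2-yl)-2,6-bis(triethylsilyloxy)hexanal | CC[Si](CC)(CC)OC[C@H](C(C)=C)[C@@](C)(C=C)C[C@H](O[Si](CC)(CC)CC)C=O | intermediate
15 | tert-butyl prop-2-enoate | C=CC(=O)OC(C)(C)C | starting material
16 | tert-butyl (4S,6R,7R)-6-ethenyl-3-hydroxy-6-methyl-2-methylidene-7-(prop-1-en-2-yl)-4,8-bis(triethylsilyloxy)octanoate (both C3 epimers) | CC[Si](CC)(CC)OC[C@H](C(C)=C)[C@@](C)(C=C)C[C@H](O[Si](CC)(CC)CC)C(O)C(=C)C(=O)OC(C)(C)C | intermediate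
17 | tert-butyl (2Z,4S,6R,7R)-2-(bromomethyl)-6-ethenyl-6-methyl-7-(prop-1-en-2-yl)-4,8-bis(triethylsilyloxy)oct-2-enoate | CC[Si](CC)(CC)OC[C@H](C(C)=C)[C@@](C)(C=C)C[C@H](O[Si](CC)(CC)CC)/C=C(\CBr)C(=O)OC(C)(C)C | intermediate
18 | tert-butyl (2Z,4S,6R,7R)-2-(bromomethyl)-6-ethenyl-7-formyl-6,8-dimethyl-4-(triethylsilyloxy)nona-2,8-dienoate | O=C[C@H](C(C)=C)[C@@](C)(C=C)C[C@H](O[Si](CC)(CC)CC)/C=C(\CBr)C(=O)OC(C)(C)C | intermediate
19 | σ-allylindium reagent from 18 (C–Br replaced by C–InBr2, drawn as the monomeric dibromide of trivalent indium) | O=C[C@H](C(C)=C)[C@@](C)(C=C)C[C@H](O[Si](CC)(CC)CC)/C=C(\C[In](Br)Br)C(=O)OC(C)(C)C | intermediate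
20 | tert-butyl 2-[(1S,2S,3R,4R,6S)-4-ethenyl-2-hydroxy-4-methyl-3-(prop-1-en-2-yl)-6-(triethylsilyloxy)cyclohexyl]prop-2-enoate | C=C[C@@]1(C)C[C@H](O[Si](CC)(CC)CC)[C@@H](C(=C)C(=O)OC(C)(C)C)[C@@H](O)[C@@H]1C(C)=C | intermediate
21 | tert-butyl 2-[(1R,2S,3R,4R,6S)-2-(tert-butyldimethylsilyloxy)-4-ethenyl-4-methyl-3-(prop-1-en-2-yl)-6-(triethylsilyloxy)cyclohexyl]prop-2-enoate | C=C[C@@]1(C)C[C@H](O[Si](CC)(CC)CC)[C@@H](C(=C)C(=O)OC(C)(C)C)[C@@H](O[Si](C)(C)C(C)(C)C)[C@@H]1C(C)=C | intermediate
22 | tert-butyl 2-[(1R,2S,3R,4R,6S)-2-(tert-butyldimethylsilyloxy)-4-ethenyl-6-hydroxy-4-methyl-3-(prop-1-en-2-yl)cyclohexyl]prop-2-enoate | C=C[C@@]1(C)C[C@H](O)[C@@H](C(=C)C(=O)OC(C)(C)C)[C@@H](O[Si](C)(C)C(C)(C)C)[C@@H]1C(C)=C | intermediate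
23 | (4R)-4-hydroxyoxolan-2-one | O=C1C[C@@H](O)CO1 | starting material
24 | dilithium salt of the alkoxide–enolate of 23 | [Li+].[Li+].[O-]C1=C[C@@H]([O-])CO1 | intermediate
25 | (4R)-3-[(dimethylamino)methyl]-4-hydroxyoxolan-2-one (C3 unassigned) | O=C1C(CN(C)C)[C@@H](O)CO1 | intermediate
26 | {[(4R)-4-hydroxy-2-oxooxolan-3-yl]methyl}trimethylammonium iodide | O=C1C(C[N+](C)(C)C)[C@@H](O)CO1.[I-] | intermediate
27 | (4R)-4-hydroxy-3-methylideneoxolan-2-one | O=C1C(=C)[C@@H](O)CO1 | intermediate
28 | lithium (3R)-3,4-dihydroxy-2-methylidenebutanoate | [Li+].[O-]C(=O)C(=C)[C@@H](O)CO | intermediate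
29 | tert-butyldimethylsilyl (3R)-3,4-bis(tert-butyldimethylsilyloxy)-2-methylidenebutanoate | C=C(C(=O)O[Si](C)(C)C(C)(C)C)[C@@H](O[Si](C)(C)C(C)(C)C)CO[Si](C)(C)C(C)(C)C | intermediate
30 | (3R)-3,4-bis(tert-butyldimethylsilyloxy)-2-methylidenebutanoic acid | C=C(C(=O)O)[C@@H](O[Si](C)(C)C(C)(C)C)CO[Si](C)(C)C(C)(C)C | intermediate
31 | (3R)-3,4-bis(tert-butyldimethylsilyloxy)-2-methylidenebutanoic 2,4,6-trichlorobenzoic anhydride | C=C(C(=O)OC(=O)c1c(Cl)cc(Cl)cc1Cl)[C@@H](O[Si](C)(C)C(C)(C)C)CO[Si](C)(C)C(C)(C)C | intermediate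
32 | tert-butyl 2-[(1R,2S,3R,4R,6S)-6-{[(3R)-3,4-bis(tert-butyldimethylsilyloxy)-2-methylidenebutanoyl]oxy}-2-(tert-butyldimethylsilyloxy)-4-ethenyl-4-methyl-3-(prop-1-en-2-yl)cyclohexyl]prop-2-enoate | C=C[C@@]1(C)C[C@H](OC(=O)C(=C)[C@@H](O[Si](C)(C)C(C)(C)C)CO[Si](C)(C)C(C)(C)C)[C@@H](C(=C)C(=O)OC(C)(C)C)[C@@H](O[Si](C)(C)C(C)(C)C)[C@@H]1C(C)=C | intermediate
33 | tert-butyl 2-[(1R,2S,3S,4R,6S)-6-{[(3R)-3,4-bis(tert-butyldimethylsilyloxy)-2-methylidenebutanoyl]oxy}-2-(tert-butyldimethylsilyloxy)-4-ethenyl-3-(3-hydroxyprop-1-en-2-yl)-4-methylcyclohexyl]prop-2-enoate | C=C[C@@]1(C)C[C@H](OC(=O)C(=C)[C@@H](O[Si](C)(C)C(C)(C)C)CO[Si](C)(C)C(C)(C)C)[C@@H](C(=C)C(=O)OC(C)(C)C)[C@@H](O[Si](C)(C)C(C)(C)C)[C@@H]1C(=C)CO | intermediate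
34 | trimethylsilyl 2-[(1R,2S,3S,4R,6S)-6-{[(3R)-3,4-bis(tert-butyldimethylsilyloxy)-2-methylidenebutanoyl]oxy}-2-(tert-butyldimethylsilyloxy)-4-ethenyl-4-methyl-3-[3-(trimethylsilyloxy)prop-1-en-2-yl]cyclohexyl]prop-2-enoate | C=C[C@@]1(C)C[C@H](OC(=O)C(=C)[C@@H](O[Si](C)(C)C(C)(C)C)CO[Si](C)(C)C(C)(C)C)[C@@H](C(=C)C(=O)O[Si](C)(C)C)[C@@H](O[Si](C)(C)C(C)(C)C)[C@@H]1C(=C)CO[Si](C)(C)C | intermediate
35 | 2-[(1S,2S,3S,4R,6S)-6-{[(3R)-3,4-dihydroxy-2-methylidenebutanoyl]oxy}-4-ethenyl-2-hydroxy-3-(3-hydroxyprop-1-en-2-yl)-4-methylcyclohexyl]prop-2-enoic acid | C=C[C@@]1(C)C[C@H](OC(=O)C(=C)[C@@H](O)CO)[C@@H](C(=C)C(=O)O)[C@@H](O)[C@@H]1C(=C)CO | target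

**Totals.** Total step count: 20. Longest linear sequence: 18 steps (steps 1–15, then 18, 19 and 20); steps 16 and 17 form the side-chain branch.

**Steps most likely to fail**

1. Step 13 (ring closure). What may go wrong: loss of the (Z)-allylmetal geometry or a competing chair would erode facial selectivity, and the allylic bromide may be consumed by protonolysis or 1,4-elimination in water before it cyclises. Fallback, setting out from 16 and coming back at 20: the approach changes from a preformed halide to catalytic umpolung of an allylic ester under anhydrous conditions. Alcohol 16 is acetylated (Ac2O, DMAP, pyridine) to the allylic acetate F3, and Swern oxidation of its primary silyl ether gives the aldehyde acetate F4. Pd(PPh3)4 (zerovalent palladium, catalytic) with InI in THF then ionises the acetate to a π-allylpalladium species that is transmetalated to the allylindium acetate iodide F5, which should close the ring through the same chair to give 20.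

2. Step 5 (Ireland–Claisen rearrangement). What may go wrong: slow or incomplete soft enolisation, the wrong ketene acetal geometry, attack of the boron Lewis acid on the benzyl ether, or poor facial control by the controller. Fallback, setting out from 8 and coming back at 10: the approach changes from reagent control to an achiral lithium enolate rearrangement with separation of diastereomers. Ester 8 is treated with LiN(i-Pr)2 and Me3SiCl/Et3N in THF at −78 °C to give the trimethylsilyl ketene acetal F1, which rearranges on warming through the same chair. Hydrolysis should give acid 10 together with its (2S,3S,5S)-diastereomer F2, the anti C2/C3 relationship being secured in both, and the two are separated by chromatography.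

3. Step 19 (allylic oxidation). What may go wrong: over-oxidation to the enal, competing attack at the ring methine, partial loss of silyl groups or low conversion on a late intermediate. Fallback, setting out from 32 and coming back at 34: the approach changes from direct C–H oxidation to epoxide isomerisation. mCPBA (NaHCO3, CH2Cl2, 0 °C) should epoxidise only the electron-rich 1,1-disubstituted alkene to give the epoxide F6. Me3SiOTf/2,6-lutidine followed by DBU then opens the epoxide at the tertiary carbon and eliminates toward the methyl group to the 2-substituted allyl silyl ether, the tert-butyl ester being converted into the silyl ester by the same reagent. This arrives at 34, which is desilylated as in step 20.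

**Further compounds**

F1 | step 5 | trimethylsilyl ketene acetal of 8 (isopropenyl cis to the allyloxy group) | C=C(C)/C=C(\OC/C=C(\C)C[C@H](O[Si](CC)(CC)CC)COCc1ccc(OC)cc1)O[Si](C)(C)C
F2 | step 5 | (2S,3S,5S)-3-ethenyl-6-[(4-methoxyphenyl)methoxy]-3-methyl-2-(prop-1-en-2-yl)-5-(triethylsilyloxy)hexanoic acid | OC(=O)[C@@H](C(C)=C)[C@](C)(C=C)C[C@H](O[Si](CC)(CC)CC)COCc1ccc(OC)cc1
F3 | step 13 | tert-butyl (4S,6R,7R)-3-acetoxy-6-ethenyl-6-methyl-2-methylidene-7-(prop-1-en-2-yl)-4,8-bis(triethylsilyloxy)octanoate | CC[Si](CC)(CC)OC[C@H](C(C)=C)[C@@](C)(C=C)C[C@H](O[Si](CC)(CC)CC)C(OC(C)=O)C(=C)C(=O)OC(C)(C)C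
F4 | step 13 | tert-butyl (4S,6R,7R)-3-acetoxy-6-ethenyl-7-formyl-6,8-dimethyl-2-methylidene-4-(triethylsilyloxy)non-8-enoate | O=C[C@H](C(C)=C)[C@@](C)(C=C)C[C@H](O[Si](CC)(CC)CC)C(OC(C)=O)C(=C)C(=O)OC(C)(C)C
F5 | step 13 | σ-allylindium acetate iodide corresponding to 19 (trivalent indium) | O=C[C@H](C(C)=C)[C@@](C)(C=C)C[C@H](O[Si](CC)(CC)CC)/C=C(\C[In](I)OC(C)=O)C(=O)OC(C)(C)C
F6 | step 19 | epoxide of 32 at the isopropenyl group (2-methyloxiran-2-yl at ring C3, both epimers) | C=C[C@@]1(C)C[C@H](OC(=O)C(=C)[C@@H](O[Si](C)(C)C(C)(C)C)CO[Si](C)(C)C(C)(C)C)[C@@H](C(=C)C(=O)OC(C)(C)C)[C@@H](O[Si](C)(C)C(C)(C)C)[C@@H]1C2(C)CO2
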